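Read each plateau as a count of turnovers per catalyst, and two of us still disagree about Thursday's flask.

all flasks: free catalyst 1 mol%; impurity 2.9 µM

|  | starting material | partner | remark | time |
|---|---|---|---|---|
| oak | 2.0 × 10⁻⁴ M | 2.5 equiv | run made earlier |  |
| maple | 1.3 × 10⁻⁴ M | 2.5 equiv | run made earlier |  |
| ash | 3.0 × 10⁻⁴ M | 2.5 equiv | run made earlier |  |
| Thursday's | 2.0 × 10⁻⁴ M | 2.50 equiv (fed, over 80 s) | all else is in the flask from the start; the feed brings no volume worth counting | 2.0 min |
| Tuesday's | 2.0 × 10⁻⁴ M | 2.50 equiv | everything together at the start | 2.0 min |
| Saturday's | 2.0 × 10⁻⁴ M (fed, over 80 s) | 2.50 equiv | all else is in the flask from the start; the feed brings no volume worth counting | 2.0 min |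

oak run (percent of the starting material charged)

| time / s | product / % | starting material / % |
|---|---|---|
| 10.0 | 34.5 | 66.4 |
| 15.0 | 39.8 | 60.5 |
| 25.0 | 45.0 | 55.1 |
| 40.0 | 45.8 | 53.5 |
| 60.0 | 46.7 | 53.1 |
| 80.0 | 47.2 | 53.4 |

maple run (percent of the starting material charged)

| time / min | product / % | starting material / % |
|---|---|---|
| 0.417 | 28.2 | 72.1 |
| 0.833 | 28.4 | 71.6 |
| 1.33 | 28.0 | 71.7 |
| 1.50 | 28.7 | 72.3 |
| 2.00 | 28.7 | 71.8 |
| 2.50 | 28.4 | 71.6 |

ash run (percent of the starting material charged)

| time / min | product / % | starting material / % |
|---|---|---|
| 0.200 | 50.8 | 50.5 |
| 0.333 | 61.5 | 37.8 |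
| 0.500 | 71.0 | 29.3 |
| 0.833 | 78.2 | 21.5 |
| 1.33 | 80.8 | 18.4 |
| 2.50 | 82.1 | 17.0 |

(each reading ± 0.3 percentage points)

* which flask leads in amount of product, in percent of the starting material charged ("all alike" within 1.5 percentage points) (Thursday's / Tuesday's / Saturday's / all alike)
* how much product is there at the end, in percent of the starting material charged: Thursday's
* how much product is there at the end, in percent of the starting material charged: Tuesday's
* how much product is there at the end, in percent of the starting material charged: Saturday's



The stock view counts charges. Oak ends with 53.4% of its starting material left, its 2.00 µM of free catalyst faces 2.9 µM of impurity, and Tuesday's and Thursday's carry the same charges. So this side expects both near oak's 47.2% and calls the feed a detail.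

The guard view, mine, asks where free catalyst goes at each moment. Free catalyst lives briefly, so I take it as steady. It leaves either to partner, which yields one product, or to impurity, which costs one catalyst and one impurity. The two exits stand in the ratio s·c(partner)/c(impurity), with s the selectivity factor. With c(partner) held at its charge, this integrates to c(product) = s·c(partner)·ln(c(impurity) at start / c(impurity) at end). Oak, its impurity falling by the catalyst charge, reads s = 0.161, and maple reads 0.191.

The guard level, the c(partner) at which the two exits are equal, is c(impurity)/s = 18.0 µM. Tuesday's starts at 500 µM, far above it. Thursday's starts with no partner, and its feed reaches the guard level after 2.88 s; until then impurity is the likelier exit. The runs hold no clock for that exit, so I commit to a bet: Thursday's catalyst dies first, and its plateau with it.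

The forecast sides with the stock view, with 45.5% for Thursday's, 47% for Tuesday's, 8% for Saturday's and Tuesday's leading; in its words, “partner supply roughly keeps up”. The simulation gives 1.06% for Thursday's, 46.6% for Tuesday's and 27.3% for Saturday's, with Tuesday's leading.

    partner → decomposed reagent (k = 0.0390 s⁻¹)
    catalyst intermediate A → catalyst intermediate B (k = 24.0 s⁻¹)
    free catalyst + impurity → spent catalyst (k = 8.10 × 10⁵ M⁻¹ s⁻¹)
    starting material + catalyst intermediate B ⇌ catalyst intermediate C (K = 3400 M⁻¹, k = 8.10 × 10⁶ M⁻¹ s⁻¹)
    partner + free catalyst → catalyst intermediate A (k = 2.10 × 10⁵ M⁻¹ s⁻¹)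
    catalyst intermediate D → free catalyst + product (k = 590 s⁻¹)
    catalyst intermediate C → catalyst intermediate D (k = 26.0 s⁻¹)

Take away the turning of free catalyst + impurity into spent catalyst and the gap between Tuesday's and Thursday's falls from 46 percentage points to 0 points, the largest single effect on it, so the stock view's claim that the feed is a detail holds in that poison-free run, though its expected yield does not. Free catalyst's half-life against impurity, reckoned for Tuesday's charge and Thursday's has the same, is 0.30 s, shorter than the 2.88 s that Thursday's feed needs to reach the guard level of 18.0 µM, both of these last two being my estimates from the oak readings. The neighbour fed 10.0 equiv of partner reaches that estimated level in 0.719 s, still behind that half-life, and gives 7.71%.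

The readings were generated by integration for an exercise, noise included.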